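**Plan** (briarane numbering: ring C1–C10, pyran O bridges C4/C8, C5=C16, C6–Cl, lactone C7–O–C19(=O)–C17(C18)–C8, cyclohexane C1/C10–C14, epoxide C11–C20; PMB = 4-methoxybenzyl, TES = SiEt3, TBS = SiMe2tBu)
1. Enabling feature: the cis-fused γ-lactone shares C7–C8 with the pyran and C8 is the ether carbon, so C7=C8 can be a cyclic enol ether and C19/C17 (with the C18 methyl) the two carbons of methylchloroketene.
2. Cuts, in order: C2–C3 (pinacol of a 2,3-dialdehyde), C9–C10 (allylsilane + C9 aldehyde), C11–O (epoxidation), C7–O (Baeyer–Villiger), then C7–C19 and C8–C17 together ((2+2) cycloaddition).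
3. Forward: dihydropyranone (aldol/cyclodehydration) → 3-methylene enol ether → cyclobutanone → γ-lactone → C6 chloride → C9 aldehyde; separately cyclohexenone → allylsilane; union at C9–C10, spiro-epoxide, and the ten-membered ring closes last.
4. Stereochemistry: C4 from a Cu(II)–pybox aldol; C6 from Luche reduction, later inverted by chloride; C7/C8 from ketene attack anti to the C6 and C4 substituents; C17 from convex-face H-atom transfer; C14 from a lipase resolution; C1 from cuprate addition anti to C14–O; C9/C10 from an open-transition-state allylation; C11 from directed equatorial epoxidation; C2/C3 from the pinacol closure.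

Key step: step 8

Remark: (4-methoxybenzyloxy)acetaldehyde 3 and (tributylstannyl)methanol 22 are taken as catalogue compounds; PMB is used on C3–O and C2–O so that both primary ethers can be cleaved together under neutral oxidative conditions late in the route.

**Route**

Step 1
Reactants: 1 ethyl 2,4-dioxopentanoate
Product: 2 ethyl (2Z)-2,4-bis(trimethylsilyloxy)penta-2,4-dienoate
Conditions: TMSOTf (2.3 equiv), Et3N (2.6 equiv), Et2O, 0 °C → rt
Reagents that add atoms: trimethylsilyl trifluoromethanesulfonate, C[Si](C)(C)OS(=O)(=O)C(F)(F)F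
Why: Soft enolisation with double O-silylation (silyl dienol ether formation) converts the enolised 1,3-diketone and then the methyl ketone into a 2-silyloxydiene whose terminal CH2 is the nucleophilic site.

Step 2
Reactants: 2 bis-silyl dienol ether; 3 (4-methoxybenzyloxy)acetaldehyde
Product: 5 ethyl (2R)-2-[(4-methoxybenzyloxy)methyl]-4-oxo-3,4-dihydro-2H-pyran-6-carboxylate, via open-chain aldol 4 (not isolated)
Conditions: [Cu((R,R)-Ph-pybox)](SbF6)2 (5 mol%), CH2Cl2, −78 °C; then TsOH·H2O (10 mol%), wet THF, rt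
Reagents that add atoms: none
Why: Vinylogous Mukaiyama aldol on the aldehyde held as a five-membered Cu(II) chelate through its ether oxygen, so the dienolate terminus attacks one carbonyl face and sets C4 as (R) (the (R,R) ligand is the antipode of the one that gives (S) adducts with alkoxyacetaldehydes), after which acid removes the silyl groups and the δ-hydroxy diketo ester cyclodehydrates through its hemiketal.

Step 3
Reactants: 5 dihydropyranone ester
Product: 8 ethyl (2R)-2-[(4-methoxybenzyloxy)methyl]-3-methylene-4-oxo-3,4-dihydro-2H-pyran-6-carboxylate, via Mannich base 6 (not isolated), via quaternary ammonium iodide 7 (not isolated)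
Conditions: LiHMDS, THF, −78 °C; Me2N=CH2+ I−, −78 → 0 °C; MeI, rt; aq NaHCO3/CH2Cl2
Reagents that add atoms: Eschenmoser's salt (dimethylmethyleneiminium iodide), C=[N+](C)C.[I-]
Why: Mannich reaction of the only possible (C5) enolate followed by quaternisation and E1cB elimination (Eschenmoser methylenation) installs C16; the cross-conjugated dienone is taken on at once to limit dimerisation.

Step 4
Reactants: 8 methylene pyranone
Product: 9 ethyl (2R,4S)-4-hydroxy-2-[(4-methoxybenzyloxy)methyl]-3-methylene-3,4-dihydro-2H-pyran-6-carboxylate (4-OH cis to the 2-side chain)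
Conditions: NaBH4, CeCl3·7H2O, MeOH, −78 °C
Reagents that add atoms: none
Why: Luche 1,2-reduction; axial hydride delivery on the half-chair with the C4 side chain pseudo-equatorial gives the pseudo-equatorial C6 alcohol cis to that side chain, as is usual for 2-substituted dihydropyran-4-ones.

Step 5
Reactants: 9 allylic alcohol
Product: 10 ethyl (2R,4S)-2-[(4-methoxybenzyloxy)methyl]-3-methylene-4-(triethylsilyloxy)-3,4-dihydro-2H-pyran-6-carboxylate
Conditions: TESCl, imidazole, CH2Cl2, 0 °C
Reagents that add atoms: chlorotriethylsilane, CC[Si](Cl)(CC)CC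
Why: Imidazole-promoted silylation caps the C6 hydroxyl as a triethylsilyl ether that can later be removed in the presence of a primary TBS ether; no stereocentre changes.

Step 6
Reactants: 10 silyl ether ester
Product: 11 [(2R,4S)-2-[(4-methoxybenzyloxy)methyl]-3-methylene-4-(triethylsilyloxy)-3,4-dihydro-2H-pyran-6-yl]methanol
Conditions: DIBAL-H (2.5 equiv), CH2Cl2, −78 °C; Rochelle salt
Reagents that add atoms: none
Why: DIBAL-H reduction of the 2-alkoxyacrylate ester to the C9 allylic alcohol removes the acceptor from C8 and turns C7=C8 into an electron-rich enol ether.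

Step 7
Reactants: 11 allylic alcohol
Product: 12 (2R,4S)-6-[(tert-butyldimethylsilyloxy)methyl]-2-[(4-methoxybenzyloxy)methyl]-3-methylene-4-(triethylsilyloxy)-3,4-dihydro-2H-pyran
Conditions: TBSCl, imidazole, DMF, 0 °C → rt
Reagents that add atoms: tert-butylchlorodimethylsilane, CC(C)(C)[Si](C)(C)Cl
Why: Silylation of the primary alcohol gives the cycloaddition substrate with C6–O (TES) and C9–O (TBS) differentiated.

Step 8
Reactants: 12 3-methylene dihydropyran enol ether; 13 2-chloropropanoyl chloride
Product: 15 8-chloro-8-methyl-4-methylene-1-[(TBS-oxy)methyl]-3-[(PMB-oxy)methyl]-5-(triethylsilyloxy)-2-oxabicyclo[4.2.0]octan-7-one (cis-fused; cyclobutanone anti to the C6 silyloxy and C4 side chain; methyl endo), via methylchloroketene 14 (not isolated)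
Conditions: 13 (3 equiv) by syringe pump over 8 h into 12 + Et3N (3.5 equiv), hexane, 40 °C
Reagents that add atoms: none
Why: Methylchloroketene, released slowly by dehydrochlorination of 13, is attacked at its carbonyl carbon (C19) by the nucleophilic β-carbon C7 of the enol ether while C17 closes onto the oxocarbenium-like C8, a concerted but asynchronous [π2s+π2a] (2+2) cycloaddition. The closest known reaction type is the cycloaddition of chloroketenes to glycals and other cyclic enol ethers. The four-membered ring closes by this cycloaddition, suprafacial on the enol ether, so the cyclobutanone is necessarily cis-fused to the pyran. C7 and C8 are set by the face of approach, the ketene coming from the face opposite the allylic C6 triethylsilyloxy group and the C4 side chain (both on the same face), and C17 by the orthogonal ketene approach that turns methyl endo (this centre is erased in step 10). Regioselectivity follows from enol ether polarisation (C19 to C7, C17 to C8), chemoselectivity over the 1,1-disubstituted C5 methylene from the far higher nucleophilicity of the enol ether, and slow generation keeps ketene dimerisation down.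

Step 9
Reactants: 15 α-chlorocyclobutanone
Product: 16 3-chloro-3-methyl-6-methylene-3a-[(TBS-oxy)methyl]-5-[(PMB-oxy)methyl]-7-(triethylsilyloxy)hexahydro-2H-furo[3,2-b]pyran-2-one (3a,7a-cis)
Conditions: mCPBA (1.3 equiv), NaHCO3, CH2Cl2, 0 °C
Reagents that add atoms: 3-chloroperoxybenzoic acid, OOC(=O)c1cccc(Cl)c1
Why: Baeyer–Villiger oxidation in which the secondary C7 migrates with retention because the chlorinated C17 migrates poorly, giving C7–O–C19; the strained α-chlorocyclobutanone reacts far faster than the deactivated C5 methylene is epoxidised.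

Step 10
Reactants: 16 α-chlorolactone
Product: 17 3-methyl-6-methylene-3a-[(TBS-oxy)methyl]-5-[(PMB-oxy)methyl]-7-(triethylsilyloxy)hexahydro-2H-furo[3,2-b]pyran-2-one (3-methyl cis to the pyran oxygen)
Conditions: Bu3SnH (1.5 equiv), AIBN (cat.), PhH, 80 °C
Reagents that add atoms: none
Why: Radical chain dechlorination in which the planar lactone α-radical takes hydrogen from the tin hydride on the convex face of the cis-fused bicycle (away from the pyran ring), leaving the C17 methyl on the concave face cis to the ring oxygen as in the target; neutral conditions avoid β-alkoxide loss from a lactone enolate.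

Step 11
Reactants: 17 lactone
Product: 18 7-hydroxy-3-methyl-6-methylene-3a-[(TBS-oxy)methyl]-5-[(PMB-oxy)methyl]hexahydro-2H-furo[3,2-b]pyran-2-one
Conditions: PPTS (cat.), MeOH/CH2Cl2, 0 °C
Reagents that add atoms: none
Why: Acid-catalysed methanolysis removes the secondary triethylsilyl ether much faster than the primary TBS ether (selective desilylation); no stereocentre changes.

Step 12
Reactants: 18 allylic alcohol
Product: 19 7-chloro-3-methyl-6-methylene-3a-[(TBS-oxy)methyl]-5-[(PMB-oxy)methyl]hexahydro-2H-furo[3,2-b]pyran-2-one (C6–Cl inverted, now cis to the lactone oxygen)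
Conditions: PPh3, hexachloroacetone, CH2Cl2, −20 → 0 °C
Reagents that add atoms: hexachloroacetone, O=C(C(Cl)(Cl)Cl)C(Cl)(Cl)Cl
Why: Appel-type chlorination through an alkoxyphosphonium chloride ion pair that collapses by SN2 with inversion at C6, a reagent pair noted for low allylic transposition; the inverted (later equatorial) chloride also lets the pyran place C3 and C9 axial for the final ring closure.

Step 13
Reactants: 19 chloride
Product: 20 7-chloro-3a-(hydroxymethyl)-3-methyl-6-methylene-5-[(PMB-oxy)methyl]hexahydro-2H-furo[3,2-b]pyran-2-one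
Conditions: HF·pyridine, pyridine, THF, 0 °C → rt
Reagents that add atoms: none
Why: Fluoride desilylation under buffered, mildly acidic conditions, chosen over basic fluoride so that the freed C9 hydroxyl does not transacylate onto the lactone.

Step 14
Reactants: 20 primary alcohol
Product: 21 7-chloro-3-methyl-6-methylene-2-oxo-5-[(PMB-oxy)methyl]hexahydro-2H-furo[3,2-b]pyran-3a-carbaldehyde
Conditions: Dess–Martin periodinane, NaHCO3, CH2Cl2, 0 °C → rt
Reagents that add atoms: none
Why: Dess–Martin oxidation of the neopentyl alcohol gives the non-enolisable C9 aldehyde under neutral conditions that leave the allylic chloride and lactone untouched.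

Step 15
Reactants: 22 (tributylstannyl)methanol
Product: 23 tributyl{[(4-methoxybenzyl)oxy]methyl}stannane
Conditions: NaH, PMBCl, Bu4NI (cat.), THF/DMF, 0 °C → rt
Reagents that add atoms: 4-methoxybenzyl chloride, COc1ccc(CCl)cc1
Why: Williamson etherification gives the precursor of an α-alkoxymethyl anion that will become C2.

Step 16
Reactants: 24 3-ethoxycyclohex-2-en-1-one
Product: 25 rac-3-ethoxy-6-hydroxycyclohex-2-en-1-one
Conditions: LDA, THF, −78 °C; 2-(phenylsulfonyl)-3-phenyloxaziridine, −78 °C; aq NH4Cl
Reagents that add atoms: 2-(phenylsulfonyl)-3-phenyloxaziridine, O=S(=O)(N1OC1c1ccccc1)c1ccccc1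
Why: Kinetic α′-deprotonation of the vinylogous ester and electrophilic hydroxylation of the enolate by the N-sulfonyloxaziridine (enolate oxidation); the racemate is resolved in step 18.

Step 17
Reactants: 25 hydroxy vinylogous ester; 23 alkoxymethylstannane
Product: 28 rac-4-hydroxy-3-{[(4-methoxybenzyl)oxy]methyl}cyclohex-2-en-1-one, via alkoxymethyllithium 26 (not isolated), via tertiary allylic alcohol 27 (not isolated)
Conditions: 23, n-BuLi, THF, −78 °C; add to 25 + LiHMDS (1 equiv), −78 → −40 °C; then 1 M HCl, 0 °C → rt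
Reagents that add atoms: water, O
Why: Tin–lithium exchange gives the alkoxymethyllithium, which adds 1,2 to the vinylogous ester carbonyl (the neighbouring hydroxyl carried as its lithium alkoxide), and acid hydrolysis with loss of the tertiary hydroxyl transposes the enone (Stork–Danheiser sequence), placing C2 on the β-carbon C1 next to the C14 carbinol.

Step 18
Reactants: 28 racemic hydroxy enone
Product: 29 (S)-4-hydroxy-3-{[(4-methoxybenzyl)oxy]methyl}cyclohex-2-en-1-one
Conditions: immobilised Candida antarctica lipase B, vinyl acetate, t-BuOMe, 30 °C, to ca. 52% conversion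
Reagents that add atoms: none
Why: Lipase-catalysed kinetic resolution by irreversible acylation: by the empirical size rule for secondary alcohols (large substituted-vinyl arm, medium CH2 arm) the (R)-carbinol is acetylated and the (S)-alcohol, which carries the C14 configuration of the target, is recovered.

Step 19
Reactants: 29 (S)-alcohol
Product: 30 (S)-3-{[(4-methoxybenzyl)oxy]methyl}-4-(triethylsilyloxy)cyclohex-2-en-1-one
Conditions: TESCl, imidazole, CH2Cl2, 0 °C
Reagents that add atoms: chlorotriethylsilane, CC[Si](Cl)(CC)CC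
Why: Silylation supplies the bulky C14 silyloxy group that steers steps 20 and 22; no stereocentre changes.

Step 20
Reactants: 30 enone
Product: 32 (3S,4S)-3-methyl-3-{[(4-methoxybenzyl)oxy]methyl}-4-(triethylsilyloxy)cyclohex-1-en-1-yl trifluoromethanesulfonate, via lithium enolate 31 (not isolated)
Conditions: Me2CuLi (from CuI + 2 MeLi), Et2O, −30 → 0 °C; then PhNTf2, THF, −78 °C → rt
Reagents that add atoms: lithium dimethylcuprate, [Li+].C[Cu-]C; N-phenylbis(trifluoromethanesulfonimide), O=S(=O)(N(c1ccccc1)S(=O)(=O)C(F)(F)F)C(F)(F)F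
Why: Conjugate addition of the Gilman cuprate anti to the adjacent C14 silyloxy group creates the quaternary C1 with methyl trans to C14–O, and O-sulfonylation of the regiodefined C10=C11 enolate (enolate trapping as enol triflate) fixes the double bond on the hindered side.

Step 21
Reactants: 32 enol triflate
Product: 33 trimethyl{[(3S,4S)-3-methyl-3-{[(4-methoxybenzyl)oxy]methyl}-4-(triethylsilyloxy)cyclohex-1-en-1-yl]methyl}silane
Conditions: Me3SiCH2MgCl, Pd(PPh3)4 (5 mol%), THF, rt
Reagents that add atoms: (trimethylsilyl)methylmagnesium chloride, C[Si](C)(C)C[Mg]Cl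
Why: Pd-catalysed Kumada coupling of the enol triflate with the silylmethyl Grignard reagent gives the allylsilane with the double bond still at C10=C11; no stereocentre is touched.

Step 22
Reactants: 21 C9 aldehyde; 33 allylsilane
Product: 34 homoallylic alcohol: C9 carbinol joining C8 of the chlorinated lactone–pyran to C10 of a 2-methyl-2-(PMB-oxymethyl)-6-methylene-3-(triethylsilyloxy)cyclohexane (C9, C10, C1, C14 as in the target)
Conditions: BF3·OEt2 (1.5 equiv), CH2Cl2, −78 → −40 °C
Reagents that add atoms: none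
Why: Hosomi–Sakurai allylation through an open antiperiplanar transition state in which the BF3-bound aldehyde reacts in its Felkin–Anh/Cornforth rotamer (C9=O anti to the C8–O bond, attack past C7–H instead of the branched C17) to set C9, while C10 is attacked anti to the pseudoaxial C1 CH2OPMB arm and away from the C14 silyloxy group, putting C9 cis to the C1 methyl with the bulky C8 and C1 anti across the new bond; loss of silicon leaves the C11 exocyclic methylene.

Step 23
Reactants: 34 silyl ether
Product: 35 C9,C14-diol (34 without the triethylsilyl group)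
Conditions: HF·pyridine, pyridine, THF, 0 °C
Reagents that add atoms: none
Why: Acidic fluoride desilylation of the secondary triethylsilyl ether, done before the acid-sensitive spiro-epoxide exists, frees the C14 hydroxyl for direction of the epoxidation and for acetylation.

Step 24
Reactants: 35 diol
Product: 36 11,20-epoxide of 35 (epoxide oxygen equatorial, cis to C14–OH; C20 axial)
Conditions: VO(acac)2 (5 mol%), t-BuOOH, CH2Cl2, 0 °C → rt
Reagents that add atoms: tert-butyl hydroperoxide, CC(C)(C)OO
Why: Hydroxyl-directed vanadium-catalysed epoxidation: only C11=C20 is homoallylic (C9–OH) and bishomoallylic (axial C14–OH) to a directing hydroxyl, so the C5 methylene is left alone, and oxygen arrives on the face cis to the C14 hydroxyl and opposite the axial C1 methyl, giving the C11 configuration of the target.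

Step 25
Reactants: 36 epoxy diol
Product: 37 9,14-diacetate of 36
Conditions: Ac2O, DMAP, Et3N, CH2Cl2, rt
Reagents that add atoms: acetic anhydride, CC(=O)OC(C)=O
Why: DMAP-catalysed acylation of both hindered secondary alcohols under basic conditions that the epoxide, chloride and lactone tolerate; no stereocentre changes.

Step 26
Reactants: 37 bis-PMB ether
Product: 38 C2,C3-diol (both primary alcohols free)
Conditions: DDQ (3 equiv), CH2Cl2/pH 7 buffer, 0 °C → rt
Reagents that add atoms: none
Why: Oxidative cleavage of both primary PMB ethers by DDQ (benzylic hydride abstraction, then hydrolysis) under buffered conditions that spare the epoxide, chloride, acetates and alkenes.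

Step 27
Reactants: 38 diol
Product: 39 C2,C3-dialdehyde
Conditions: Dess–Martin periodinane (3 equiv), NaHCO3, CH2Cl2, 0 °C → rt; used at once
Reagents that add atoms: none
Why: Double Dess–Martin oxidation under neutral buffered conditions so that the C4 α-stereocentre and the C5 methylene do not isomerise.

Step 28
Reactants: 39 dialdehyde
Product: 40 CNP0340728.1
Conditions: SmI2 (3 equiv), THF, −78 → 0 °C, slow addition to 2 mM final concentration
Reagents that add atoms: none
Why: Intramolecular pinacol coupling of the two ketyls closes C2–C3 and the ten-membered ring; medium-ring pinacol closures favour the trans (threo) diol because the two samarium alkoxides avoid each other across the new bond, the C3 carbonyl should react in its dipole-minimised rotamer (C=O anti to C4–O) on the face next to H-4, and the neopentyl C2 carbonyl presents the face turned away from the axial C1 methyl and C14 acetate, which together should give the 2,3-diol of the target.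

**Compound list**

1 | ethyl 2,4-dioxopentanoate | CCOC(=O)C(=O)CC(C)=O | starting material
2 | ethyl (2Z)-2,4-bis(trimethylsilyloxy)penta-2,4-dienoate | C=C(O[Si](C)(C)C)/C=C(\O[Si](C)(C)C)C(=O)OCC | intermediate
3 | (4-methoxybenzyloxy)acetaldehyde | O=CCOCc1ccc(OC)cc1 | starting material
4 | ethyl (5R)-5-hydroxy-6-(4-methoxybenzyloxy)-2,4-dioxohexanoate | CCOC(=O)C(=O)CC(=O)C[C@H](COCc1ccc(OC)cc1)O | intermediate (not isolated)
5 | ethyl (2R)-2-[(4-methoxybenzyloxy)methyl]-4-oxo-3,4-dihydro-2H-pyran-6-carboxylate | O=C1C[C@H](COCc2ccc(OC)cc2)OC(C(=O)OCC)=C1 | intermediate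
6 | ethyl (2R)-3-[(dimethylamino)methyl]-2-[(4-methoxybenzyloxy)methyl]-4-oxo-3,4-dihydro-2H-pyran-6-carboxylate (2,3-trans) | CN(C)C[C@H]1[C@H](COCc2ccc(OC)cc2)OC(C(=O)OCC)=CC1=O | intermediate (not isolated)
7 | N-methyl quaternary ammonium iodide of 6 | C[N+](C)(C)C[C@H]1[C@H](COCc2ccc(OC)cc2)OC(C(=O)OCC)=CC1=O.[I-] | intermediate (not isolated)
8 | ethyl (2R)-2-[(4-methoxybenzyloxy)methyl]-3-methylene-4-oxo-3,4-dihydro-2H-pyran-6-carboxylate | C=C1[C@H](COCc2ccc(OC)cc2)OC(C(=O)OCC)=CC1=O | intermediate
9 | ethyl (2R,4S)-4-hydroxy-2-[(4-methoxybenzyloxy)methyl]-3-methylene-3,4-dihydro-2H-pyran-6-carboxylate | C=C1[C@H](COCc2ccc(OC)cc2)OC(C(=O)OCC)=C[C@@H]1O | intermediate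
10 | ethyl (2R,4S)-2-[(4-methoxybenzyloxy)methyl]-3-methylene-4-(triethylsilyloxy)-3,4-dihydro-2H-pyran-6-carboxylate | C=C1[C@H](COCc2ccc(OC)cc2)OC(C(=O)OCC)=C[C@@H]1O[Si](CC)(CC)CC | intermediate
11 | [(2R,4S)-2-[(4-methoxybenzyloxy)methyl]-3-methylene-4-(triethylsilyloxy)-3,4-dihydro-2H-pyran-6-yl]methanol | C=C1[C@H](COCc2ccc(OC)cc2)OC(CO)=C[C@@H]1O[Si](CC)(CC)CC | intermediate
12 | (2R,4S)-6-[(tert-butyldimethylsilyloxy)methyl]-2-[(4-methoxybenzyloxy)methyl]-3-methylene-4-(triethylsilyloxy)-3,4-dihydro-2H-pyran | C=C1[C@H](COCc2ccc(OC)cc2)OC(CO[Si](C)(C)C(C)(C)C)=C[C@@H]1O[Si](CC)(CC)CC | intermediate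
13 | 2-chloropropanoyl chloride | CC(Cl)C(Cl)=O | starting material
14 | methylchloroketene | CC(Cl)=C=O | intermediate (not isolated)
15 | pyran-fused α-chlorocyclobutanone (2-oxabicyclo[4.2.0]octan-7-one; cis-fused, Cl exo, Me endo) | C=C1[C@H](COCc2ccc(OC)cc2)O[C@]3([C@@](Cl)(C)C(=O)[C@H]3[C@@H]1O[Si](CC)(CC)CC)CO[Si](C)(C)C(C)(C)C | intermediate
16 | α-chloro-γ-lactone (3-chloro-3-methyl-6-methylene-hexahydrofuro[3,2-b]pyran-2-one with 3a-CH2OTBS, 5-CH2OPMB, 7-OTES) | C=C1[C@H](COCc2ccc(OC)cc2)O[C@]3([C@@](Cl)(C)C(=O)O[C@H]3[C@@H]1O[Si](CC)(CC)CC)CO[Si](C)(C)C(C)(C)C | intermediate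
17 | dechlorinated lactone (3-Me cis to pyran O; 3a-CH2OTBS, 5-CH2OPMB, 7-OTES) | C=C1[C@H](COCc2ccc(OC)cc2)O[C@]3([C@@H](C)C(=O)O[C@H]3[C@@H]1O[Si](CC)(CC)CC)CO[Si](C)(C)C(C)(C)C | intermediate
18 | 7-hydroxy lactone (C6–OH) | C=C1[C@H](COCc2ccc(OC)cc2)O[C@]3([C@@H](C)C(=O)O[C@H]3[C@@H]1O)CO[Si](C)(C)C(C)(C)C | intermediate
19 | 7-chloro lactone (C6–Cl, inverted) | C=C1[C@H](COCc2ccc(OC)cc2)O[C@]3([C@@H](C)C(=O)O[C@H]3[C@H]1Cl)CO[Si](C)(C)C(C)(C)C | intermediate
20 | 7-chloro-3a-(hydroxymethyl) lactone (C9–OH) | C=C1[C@H](COCc2ccc(OC)cc2)O[C@]3([C@@H](C)C(=O)O[C@H]3[C@H]1Cl)CO | intermediate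
21 | 7-chloro lactone 3a-carbaldehyde (C9 aldehyde) | C=C1[C@H](COCc2ccc(OC)cc2)O[C@]3([C@@H](C)C(=O)O[C@H]3[C@H]1Cl)C=O | intermediate
22 | (tributylstannyl)methanol | CCCC[Sn](CCCC)(CCCC)CO | starting material
23 | tributyl{[(4-methoxybenzyl)oxy]methyl}stannane | CCCC[Sn](CCCC)(CCCC)COCc1ccc(OC)cc1 | intermediate
24 | 3-ethoxycyclohex-2-en-1-one | CCOC1=CC(=O)CCC1 | starting material
25 | rac-3-ethoxy-6-hydroxycyclohex-2-en-1-one | CCOC1=CC(=O)C(O)CC1 | intermediate
26 | [(4-methoxybenzyl)oxy]methyllithium | [Li]COCc1ccc(OC)cc1 | intermediate (not isolated)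
27 | 3-ethoxy-1-{[(4-methoxybenzyl)oxy]methyl}cyclohex-2-ene-1,6-diol (racemic, both diastereomers, as dilithium salt) | CCOC1=CC(O)(COCc2ccc(OC)cc2)C(O)CC1 | intermediate (not isolated)
28 | rac-4-hydroxy-3-{[(4-methoxybenzyl)oxy]methyl}cyclohex-2-en-1-one | O=C1CCC(O)C(COCc2ccc(OC)cc2)=C1 | intermediate
29 | (S)-4-hydroxy-3-{[(4-methoxybenzyl)oxy]methyl}cyclohex-2-en-1-one | O=C1CC[C@H](O)C(COCc2ccc(OC)cc2)=C1 | intermediate
30 | (S)-3-{[(4-methoxybenzyl)oxy]methyl}-4-(triethylsilyloxy)cyclohex-2-en-1-one | O=C1CC[C@H](O[Si](CC)(CC)CC)C(COCc2ccc(OC)cc2)=C1 | intermediate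
31 | lithium (3S,4S)-3-methyl-3-(PMB-oxymethyl)-4-(triethylsilyloxy)cyclohex-1-en-1-olate | CC[Si](CC)(CC)O[C@H]1CCC(O[Li])=C[C@@]1(C)COCc1ccc(OC)cc1 | intermediate (not isolated)
32 | (3S,4S)-3-methyl-3-(PMB-oxymethyl)-4-(triethylsilyloxy)cyclohex-1-en-1-yl triflate | CC[Si](CC)(CC)O[C@H]1CCC(OS(=O)(=O)C(F)(F)F)=C[C@@]1(C)COCc1ccc(OC)cc1 | intermediate
33 | trimethyl{[(3S,4S)-3-methyl-3-(PMB-oxymethyl)-4-(triethylsilyloxy)cyclohex-1-en-1-yl]methyl}silane | CC[Si](CC)(CC)O[C@H]1CCC(C[Si](C)(C)C)=C[C@@]1(C)COCc1ccc(OC)cc1 | intermediate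
34 | C9–C10 coupled homoallylic alcohol (C9–OH, C11=CH2, C14–OTES, C2–OPMB, C3–OPMB, C6–Cl) | C=C1[C@H](COCc2ccc(OC)cc2)O[C@]3([C@@H](C)C(=O)O[C@H]3[C@H]1Cl)[C@@H](O)[C@H]1C(=C)CC[C@H](O[Si](CC)(CC)CC)[C@]1(C)COCc1ccc(OC)cc1 | intermediate
35 | C9,C14-diol | C=C1[C@H](COCc2ccc(OC)cc2)O[C@]3([C@@H](C)C(=O)O[C@H]3[C@H]1Cl)[C@@H](O)[C@H]1C(=C)CC[C@H](O)[C@]1(C)COCc1ccc(OC)cc1 | intermediate
36 | 11,20-epoxy C9,C14-diol | C=C1[C@H](COCc2ccc(OC)cc2)O[C@]3([C@@H](C)C(=O)O[C@H]3[C@H]1Cl)[C@@H](O)[C@H]1[C@]3(CC[C@H](O)[C@]1(C)COCc1ccc(OC)cc1)CO3 | intermediate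
37 | 11,20-epoxy 9,14-diacetate bis-PMB ether | C=C1[C@H](COCc2ccc(OC)cc2)O[C@]3([C@@H](C)C(=O)O[C@H]3[C@H]1Cl)[C@@H](OC(C)=O)[C@H]1[C@]3(CC[C@H](OC(C)=O)[C@]1(C)COCc1ccc(OC)cc1)CO3 | intermediate
38 | C2,C3-diol (seco-2,3 diol) | C=C1[C@H](CO)O[C@]3([C@@H](C)C(=O)O[C@H]3[C@H]1Cl)[C@@H](OC(C)=O)[C@H]1[C@]3(CC[C@H](OC(C)=O)[C@]1(C)CO)CO3 | intermediate
39 | C2,C3-dialdehyde | C=C1[C@H](C=O)O[C@]3([C@@H](C)C(=O)O[C@H]3[C@H]1Cl)[C@@H](OC(C)=O)[C@H]1[C@]3(CC[C@H](OC(C)=O)[C@]1(C)C=O)CO3 | intermediate
40 | CNP0340728.1 | C=C1[C@H]2O[C@]3([C@@H](C)C(=O)O[C@H]3[C@H]1Cl)[C@@H](OC(C)=O)[C@H]1[C@]3(CC[C@H](OC(C)=O)[C@]1(C)[C@@H](O)[C@@H]2O)CO3 | target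

**Count and risks**

Total step count: 28. Longest linear sequence: 21 steps (steps 1–14, then 22–28); the allylsilane branch is 7 steps (15–21).

Steps most likely to fail:

Step 28. The dialdehyde must fold the pyran into the chair with C3 and C9 axial before the two ketyls can meet. If that is slow, intermolecular coupling, plain reduction back to the diol, or electron transfer to the allylic C6 chloride can take over. In addition, no reagent secures the trans and facial outcome at C2/C3; it rests on conformational argument only.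

Step 22. Bond formation between a neopentyl-type allylsilane terminus and an α-quaternary aldehyde may be too slow, so that protodesilylation of 33 or a Lewis-acid carbonyl-ene reaction of the aldehyde with the C5 methylene competes; face selection at the aldehyde may also be low. Fallback, from 30: the cuprate addition is repeated with Me3SiCl trapping and the silyl enol ether F1 is isolated. A Mukaiyama aldol of F1 with 21 gives the β-hydroxy ketone F2; MgBr2·OEt2 (chelate between C9=O and the pyran oxygen) or BF3·OEt2 can be chosen, which gives access to either aldehyde face. Takai–Lombardo methylenation of the C11 ketone (Zn, CH2Br2, TiCl4) returns at 34.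

Step 8. Dimerisation or oligomerisation of the monoalkyl chloroketene may outrun addition to the trisubstituted, C8-branched enol ether, and the ammonium chloride may start Ferrier-type loss of the allylic C6 silyloxy group. Fallback, from 12: dichloroketene (Cl2CHCOCl, Et3N, hexane), the most electrophilic and best precedented ketene for glycals, gives the dichlorocyclobutanone F3. Baeyer–Villiger oxidation (mCPBA, NaHCO3) gives the dichlorolactone F4, and Bu3SnH (2.2 equiv)/AIBN gives the unsubstituted lactone F5. LiHMDS/MeI at −78 °C methylates C17 from the convex face to the 17-epimer F6. A second deprotonation with kinetic protonation from the same face (LiHMDS; then AcOH, −78 °C) turns the methyl to the concave face, returning at 17.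

**Further compounds**

F1 | step 22 | trimethylsilyl enol ether of the cuprate adduct of 30 | CC[Si](CC)(CC)O[C@H]1CCC(O[Si](C)(C)C)=C[C@@]1(C)COCc1ccc(OC)cc1
F2 | step 22 | C9-hydroxy C11-ketone (aldol adduct) | C=C1[C@H](COCc2ccc(OC)cc2)O[C@]3([C@@H](C)C(=O)O[C@H]3[C@H]1Cl)[C@@H](O)[C@H]1C(=O)CC[C@H](O[Si](CC)(CC)CC)[C@]1(C)COCc1ccc(OC)cc1
F3 | step 8 | 8,8-dichlorocyclobutanone analogue of 15 | C=C1[C@H](COCc2ccc(OC)cc2)O[C@]3(C(Cl)(Cl)C(=O)[C@H]3[C@@H]1O[Si](CC)(CC)CC)CO[Si](C)(C)C(C)(C)C
F4 | step 8 | 3,3-dichlorolactone analogue of 16 | C=C1[C@H](COCc2ccc(OC)cc2)O[C@]3(C(Cl)(Cl)C(=O)O[C@H]3[C@@H]1O[Si](CC)(CC)CC)CO[Si](C)(C)C(C)(C)C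
F5 | step 8 | 3-unsubstituted lactone (17 without the C18 methyl) | C=C1[C@H](COCc2ccc(OC)cc2)O[C@]3(CC(=O)O[C@H]3[C@@H]1O[Si](CC)(CC)CC)CO[Si](C)(C)C(C)(C)C
F6 | step 8 | 17-epimer of 17 | C=C1[C@H](COCc2ccc(OC)cc2)O[C@]3([C@H](C)C(=O)O[C@H]3[C@@H]1O[Si](CC)(CC)CC)CO[Si](C)(C)C(C)(C)C
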